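**Retrosynthetic overview**
1. The C8'–C9' bond is cut between the dihydrofuran end and the polyene. Ring C (O–C5'–C6'=C7'–C8') is the cycloisomer of the α-hydroxyallene C5'(OH)–C6'=C7'=C8', which is the syn-SN2' product of a C5'–C6' oxirane carrying the terminal alkyne C7'≡C8'–H. So 24 ⇒ alkynyl oxirane 5 (C11) + octaenyl boronate 22 (C29); the oxirane is a ring absent from the target whose C6'–O bond steers C8' and is cleaved in the same operation.
2. 22 ⇒ Wittig at C11=C12 of C15 phosphonium salt 14 with boryl pentaenal 21; 21 ⇒ Horner–Wadsworth–Emmons at C11'=C12' of C10 dialdehyde 20 with boryl phosphonate 19 (from ethyl but-2-ynoate 15).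
3. Both end groups come from one Sharpless epoxidation (2 → 3 → 4): 4 → alkyne 5; 4 → Wharton transposition, ozonolysis → (R)-hydroxy ketone 7 → acetylide addition anti to the C5–O bond → cis-5,6-diol.
4. Ring order: rings A and B (cyclohexanes) are bought with β-cyclocitral; the temporary oxirane is made in step 2; ring C is made last, in the key step, together with the C8'–C9' bond and the C8' stereocenter.

Key step: step 17

Remark: carotenoid numbering is used (primed atoms and ring B belong to the dihydrofuran end, unprimed atoms and ring A to the diol end, ring C is the dihydrofuran); 1, 9, 15 and 20 are taken as purchased.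

**Step 1**
Reactants: 1 β-cyclocitral
Product: 2 β-cyclogeraniol
Conditions: NaBH4, MeOH, 0 °C
Reagents that add atoms: none
Why: Borohydride 1,2-reduction of the hindered enal gives the allylic alcohol that will direct the epoxidation; no stereocenter is formed.

**Step 2**
Reactants: 2 β-cyclogeraniol
Product: 3 [(1R,6R)-2,2,6-trimethyl-7-oxabicyclo[4.1.0]heptan-1-yl]methanol
Conditions: Ti(OiPr)4 (10 mol %), D-(−)-diethyl tartrate (12 mol %), t-BuOOH, 4 Å MS, CH2Cl2, −20 °C
Reagents that add atoms: tert-butyl hydroperoxide CC(C)(C)OO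
Why: Katsuki–Sharpless asymmetric epoxidation of the tetrasubstituted allylic alcohol; D-(−)-tartrate should deliver oxygen to the face that makes C5' (R) and, through the cis ring fusion, C6' (R), the mirror-image sense of the (2S,3S) epoxide that L-(+)-tartrate gives with geraniol.

**Step 3**
Reactants: 3 epoxy alcohol
Product: 4 (1S,6R)-2,2,6-trimethyl-7-oxabicyclo[4.1.0]heptane-1-carbaldehyde
Conditions: Pr4N[RuO4] (5 mol %), N-methylmorpholine N-oxide, 4 Å MS, CH2Cl2, rt
Reagents that add atoms: none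
Why: Ley–Griffith oxidation under neutral conditions spares the tetrasubstituted oxirane, and the aldehyde has no α-hydrogen so it cannot epimerize.

**Step 4**
Reactants: 4 epoxy aldehyde
Product: 5 (1R,6R)-1-ethynyl-2,2,6-trimethyl-7-oxabicyclo[4.1.0]heptane
Conditions: dimethyl (1-diazo-2-oxopropyl)phosphonate, K2CO3, MeOH, 0 °C → rt
Reagents that add atoms: dimethyl (1-diazo-2-oxopropyl)phosphonate COP(=O)(OC)C(=[N+]=[N-])C(C)=O
Why: Seyferth–Gilbert homologation in the Ohira–Bestmann form converts the non-enolizable aldehyde into the terminal alkyne under mild base that leaves the oxirane and both stereocenters untouched.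

**Step 5**
Reactants: 4 epoxy aldehyde
Product: 6 (1R)-1,3,3-trimethyl-2-methylidenecyclohexan-1-ol
Conditions: N2H4·H2O, AcOH (cat.), MeOH, 0 °C → rt
Reagents that add atoms: none
Why: Wharton transposition, in which the hydrazone opens the oxirane at C6 and loses N2 to give the exocyclic alkene while the C5–O bond and hence the (R) center are retained.

**Step 6**
Reactants: 6 methylidene carbinol
Product: 7 (2R)-2-hydroxy-2,6,6-trimethylcyclohexan-1-one
Conditions: O3, CH2Cl2/MeOH, −78 °C; then Me2S
Reagents that add atoms: ozone [O-][O+]=O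
Why: Ozonolysis of the 1,1-disubstituted alkene excises the methylidene carbon and unveils the C6 ketone without touching the tertiary carbinol center.

**Step 7**
Reactants: 7 hydroxy ketone
Product: 8 (2R)-2,6,6-trimethyl-2-[(triethylsilyl)oxy]cyclohexan-1-one
Conditions: Et3SiOTf, 2,6-lutidine, CH2Cl2, −78 → 0 °C
Reagents that add atoms: triethylsilyl trifluoromethanesulfonate CC[Si](CC)(CC)OS(=O)(=O)C(F)(F)F
Why: Silyl triflate silylation of the hindered tertiary alcohol installs a bulky, non-chelating ether so that the next addition is not chelation-controlled.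

**Step 8**
Reactants: 8 silyloxy ketone; 9 (2E)-3-methylpent-2-en-4-yn-1-ol
Product: 10 (2E)-5-[(1R,2R)-1-hydroxy-2,6,6-trimethyl-2-[(triethylsilyl)oxy]cyclohexyl]-3-methylpent-2-en-4-yn-1-ol
Conditions: 9, n-BuLi (2.05 equiv), THF, −78 → 0 °C; then 8, −78 °C → rt; H2O quench
Reagents that add atoms: none
Why: 1,2-addition of the dilithio acetylide to the non-enolizable ketone; in the chair with the C5–OSi bond axial, the silyloxy group and one C1 methyl shield one face, so the small nucleophile should enter axially anti to the C–O bond (polar Felkin–Anh) and set C6 with its hydroxyl cis to the C5 oxygen.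

**Step 9**
Reactants: 10 ynediol mono-silyl ether
Product: 12 (1S,2R)-1-[(1E,3E)-5-hydroxy-3-methylpenta-1,3-dien-1-yl]-2,6,6-trimethylcyclohexane-1,2-diol, via silyl ether 11 (not isolated)
Conditions: NaAlH2(OCH2CH2OCH3)2, THF, 0 °C → rt; aq. NaOH work-up; then Bu4NF, THF, rt
Reagents that add atoms: none
Why: Alkoxide-directed trans-hydroalumination of the propargylic alcohol (Chan-type reduction) should give the (7E)-alkene while the (9E)-alkene is kept, and fluoride then removes the silyl ether.

**Step 10**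
Reactants: 12 triol
Product: 14 [(2E,4E)-5-[(1S,2R)-1,2-dihydroxy-2,6,6-trimethylcyclohexyl]-3-methylpenta-2,4-dien-1-yl]triphenylphosphonium bromide, via allylic bromide 13 (not isolated)
Conditions: CBr4, PPh3, CH2Cl2, −20 °C; then PPh3, CH3CN/EtOAc, rt
Reagents that add atoms: tetrabromomethane BrC(Br)(Br)Br; triphenylphosphine c1ccc(cc1)P(c1ccccc1)c1ccccc1
Why: Appel bromination is selective for the primary allylic hydroxyl over the two tertiary ones under neutral conditions, and the allylic bromide is quaternized in the same flask by triphenylphosphine (SN2).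

**Step 11**
Reactants: 15 ethyl but-2-ynoate
Product: 16 ethyl (2Z)-3-(4,4,5,5-tetramethyl-1,3,2-dioxaborolan-2-yl)but-2-enoate
Conditions: CuCl (3 mol %), Xantphos (3 mol %), NaOtBu (6 mol %), B2pin2, MeOH (2 equiv), THF, rt
Reagents that add atoms: bis(pinacolato)diboron CC1(C)OB(OC1(C)C)B1OC(C)(C)C(C)(C)O1
Why: Copper-catalysed β-borylation of the ynoate (syn boryl-cupration, then protonation) places boron on C3 cis to the new hydrogen, so boron is trans to the ester as the (9'E) chain geometry requires.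

**Step 12**
Reactants: 16 boryl enoate
Product: 17 (2Z)-3-(4,4,5,5-tetramethyl-1,3,2-dioxaborolan-2-yl)but-2-en-1-ol
Conditions: i-Bu2AlH (2.2 equiv), CH2Cl2, −78 °C; aq. potassium sodium tartrate work-up
Reagents that add atoms: none
Why: Ester-to-alcohol reduction with the aluminium hydride at low temperature leaves the alkenyl boronate and the double-bond geometry intact.

**Step 13**
Reactants: 17 boryl allylic alcohol
Product: 18 2-[(2Z)-4-bromobut-2-en-2-yl]-4,4,5,5-tetramethyl-1,3,2-dioxaborolane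
Conditions: CBr4, PPh3, CH2Cl2, 0 °C
Reagents that add atoms: tetrabromomethane BrC(Br)(Br)Br
Why: Appel bromination converts the primary allylic alcohol into the bromide under neutral conditions without allylic transposition.

**Step 14**
Reactants: 18 boryl allylic bromide
Product: 19 diethyl [(2Z)-3-(4,4,5,5-tetramethyl-1,3,2-dioxaborolan-2-yl)but-2-en-1-yl]phosphonate
Conditions: P(OEt)3, neat, 100 °C
Reagents that add atoms: triethyl phosphite CCOP(OCC)OCC
Why: Michaelis–Arbuzov reaction of the primary allylic bromide gives the allylic phosphonate by SN2 attack at the unhindered carbon.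

**Step 15**
Reactants: 19 boryl phosphonate; 20 (2E,4E,6E)-2,7-dimethylocta-2,4,6-trienedial
Product: 21 (2E,4E,6E,8E,10Z)-2,7-dimethyl-11-(4,4,5,5-tetramethyl-1,3,2-dioxaborolan-2-yl)dodeca-2,4,6,8,10-pentaenal
Conditions: 19, NaN(SiMe3)2, THF, −78 °C; then added to 20 (3 equiv), −78 → 0 °C, dark
Reagents that add atoms: none
Why: Horner–Wadsworth–Emmons olefination of the allylic phosphonate anion with an excess of the symmetrical dialdehyde should give the mono-adduct with the new C11'=C12' bond (E).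

**Step 16**
Reactants: 14 C15 phosphonium bromide; 21 boryl pentaenal
Product: 22 (1S,2R)-1-[(1E,3E,5E,7E,9E,11E,13E,15Z)-3,7,12-trimethyl-16-(4,4,5,5-tetramethyl-1,3,2-dioxaborolan-2-yl)heptadeca-1,3,5,7,9,11,13,15-octaen-1-yl]-2,6,6-trimethylcyclohexane-1,2-diol
Conditions: 1,2-epoxybutane/EtOH (1:1), 70 °C, argon, dark; then heptane, 80 °C
Reagents that add atoms: none
Why: Wittig olefination with the ylide generated under neutral conditions by 1,2-epoxybutane tolerates the free diol and the boronate, and heating should equilibrate the new C11=C12 bond toward the (E) isomer as is usual for carotenoid polyenes.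

**Step 17**
Reactants: 5 alkynyl oxirane; 22 octaenyl boronate
Product: 24 (5R,6S,5'R,8'R)-5',8'-epoxy-5,6,5',8'-tetrahydro-β,β-carotene-5,6-diol, via α-hydroxyallene 23 (not isolated)
Conditions: [Rh(OH)(cod)]2 (5 mol %), THF/H2O (20:1), 30 °C, argon, dark; then AgNO3 (20 mol %), CaCO3, acetone/H2O, 25 °C, dark
Reagents that add atoms: none
Why: Proposed new method: the rhodium hydroxide transmetalates with the C9'–B bond of 22, the alkenyl–rhodium adds syn across C7'≡C8' of 5 with the metal on C7' (held by the oxirane oxygen) and the polyene on C8', and syn β-oxygen elimination opens the C6'–O bond to the α-hydroxyallene 23 (net syn-SN2'), the rhodium alkoxide turning over with the next boronate; AgNO3 then binds C7'=C8', the C5' hydroxyl closes on C8' anti to silver, and protodemetalation gives ring C. The closest known reactions are the rhodium-catalysed syn-selective arylation of internal alkynyl oxiranes with arylboronic acids (and the iron-catalysed syn-SN2' opening of propargyl epoxides by Grignard reagents), followed by silver- or gold-catalysed cycloisomerization of α-hydroxyallenes to 2,5-dihydrofurans; new here are the terminal alkyne, the polyenyl boronate and the union of both events in one flask. Ring C closes in a 5-endo-trig mode onto the allene terminus. C8' is set by relay: the C6'–O bond of the oxirane (fixed in step 2) fixes the allene axis with C9' syn to the departing oxygen, and oxy-metalation in the plane of the C7'=C8' π bond turns that axis into the (8'R) center with C9' trans to the C5' methyl, while C5' keeps its C–O bond throughout. The step needs syn over anti SN2' selectivity (secured by O→Rh chelation, whereas zerovalent palladium would give the anti, 8'S series), carbometalation with the polyene on C8' and not C7' (C7' is neopentyl and oxygen-directed for rhodium), and an intact allene axis (weak π-acid, CaCO3 buffer, short contact in the dark).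

**Compound list**
1 | β-cyclocitral (2,6,6-trimethylcyclohex-1-ene-1-carbaldehyde) | CC1=C(C=O)C(C)(C)CCC1 | starting material
2 | β-cyclogeraniol ((2,6,6-trimethylcyclohex-1-en-1-yl)methanol) | CC1=C(CO)C(C)(C)CCC1 | intermediate
3 | [(1R,6R)-2,2,6-trimethyl-7-oxabicyclo[4.1.0]heptan-1-yl]methanol | OC[C@@]12O[C@]1(C)CCCC2(C)C | intermediate
4 | (1S,6R)-2,2,6-trimethyl-7-oxabicyclo[4.1.0]heptane-1-carbaldehyde | O=C[C@@]12O[C@]1(C)CCCC2(C)C | intermediate
5 | (1R,6R)-1-ethynyl-2,2,6-trimethyl-7-oxabicyclo[4.1.0]heptane | C#C[C@@]12O[C@]1(C)CCCC2(C)C | intermediate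
6 | (1R)-1,3,3-trimethyl-2-methylidenecyclohexan-1-ol | C=C1C(C)(C)CCC[C@@]1(C)O | intermediate
7 | (2R)-2-hydroxy-2,6,6-trimethylcyclohexan-1-one | O=C1C(C)(C)CCC[C@@]1(C)O | intermediate
8 | (2R)-2,6,6-trimethyl-2-[(triethylsilyl)oxy]cyclohexan-1-one | O=C1C(C)(C)CCC[C@@]1(C)O[Si](CC)(CC)CC | intermediate
9 | (2E)-3-methylpent-2-en-4-yn-1-ol | C#C/C(C)=C/CO | starting material
10 | (2E)-5-[(1R,2R)-1-hydroxy-2,6,6-trimethyl-2-[(triethylsilyl)oxy]cyclohexyl]-3-methylpent-2-en-4-yn-1-ol | OC/C=C(C)/C#C[C@]1(O)C(C)(C)CCC[C@@]1(C)O[Si](CC)(CC)CC | intermediate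
11 | (2E,4E)-5-[(1S,2R)-1-hydroxy-2,6,6-trimethyl-2-[(triethylsilyl)oxy]cyclohexyl]-3-methylpenta-2,4-dien-1-ol | OC/C=C(C)/C=C/[C@]1(O)C(C)(C)CCC[C@@]1(C)O[Si](CC)(CC)CC | intermediate
12 | (1S,2R)-1-[(1E,3E)-5-hydroxy-3-methylpenta-1,3-dien-1-yl]-2,6,6-trimethylcyclohexane-1,2-diol | OC/C=C(C)/C=C/[C@]1(O)C(C)(C)CCC[C@@]1(C)O | intermediate
13 | (1S,2R)-1-[(1E,3E)-5-bromo-3-methylpenta-1,3-dien-1-yl]-2,6,6-trimethylcyclohexane-1,2-diol | BrC/C=C(C)/C=C/[C@]1(O)C(C)(C)CCC[C@@]1(C)O | intermediate
14 | [(2E,4E)-5-[(1S,2R)-1,2-dihydroxy-2,6,6-trimethylcyclohexyl]-3-methylpenta-2,4-dien-1-yl]triphenylphosphonium bromide | [Br-].C(/C=C(C)/C=C/[C@]1(O)C(C)(C)CCC[C@@]1(C)O)[P+](c1ccccc1)(c1ccccc1)c1ccccc1 | intermediate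
15 | ethyl but-2-ynoate | CC#CC(=O)OCC | starting material
16 | ethyl (2Z)-3-(4,4,5,5-tetramethyl-1,3,2-dioxaborolan-2-yl)but-2-enoate (boron trans to the ester) | CCOC(=O)/C=C(\C)B1OC(C)(C)C(C)(C)O1 | intermediate
17 | (2Z)-3-(4,4,5,5-tetramethyl-1,3,2-dioxaborolan-2-yl)but-2-en-1-ol | OC/C=C(\C)B1OC(C)(C)C(C)(C)O1 | intermediate
18 | 2-[(2Z)-4-bromobut-2-en-2-yl]-4,4,5,5-tetramethyl-1,3,2-dioxaborolane | BrC/C=C(\C)B1OC(C)(C)C(C)(C)O1 | intermediate
19 | diethyl [(2Z)-3-(4,4,5,5-tetramethyl-1,3,2-dioxaborolan-2-yl)but-2-en-1-yl]phosphonate | CCOP(=O)(OCC)C/C=C(\C)B1OC(C)(C)C(C)(C)O1 | intermediate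
20 | (2E,4E,6E)-2,7-dimethylocta-2,4,6-trienedial (C10 dialdehyde) | O=C/C(C)=C/C=C/C=C(\C)C=O | starting material
21 | (2E,4E,6E,8E,10Z)-2,7-dimethyl-11-(4,4,5,5-tetramethyl-1,3,2-dioxaborolan-2-yl)dodeca-2,4,6,8,10-pentaenal | O=C/C(C)=C/C=C/C=C(C)/C=C/C=C(\C)B1OC(C)(C)C(C)(C)O1 | intermediate
22 | (1S,2R)-1-[(1E,3E,5E,7E,9E,11E,13E,15Z)-3,7,12-trimethyl-16-(4,4,5,5-tetramethyl-1,3,2-dioxaborolan-2-yl)heptadeca-1,3,5,7,9,11,13,15-octaen-1-yl]-2,6,6-trimethylcyclohexane-1,2-diol | CC(/C=C/C=C(C)/C=C/[C@]1(O)C(C)(C)CCC[C@@]1(C)O)=C\C=C\C=C(C)\C=C\C=C(/C)B1OC(C)(C)C(C)(C)O1 | intermediate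
23 | (5R,6S,5'R)-6',7'-didehydro-5,6,5',6'-tetrahydro-β,β-carotene-5,6,5'-triol, allene axis (aS), C9' on the side of the C5' oxygen | CC(/C=C/C=C(C)/C=C/[C@]1(O)C(C)(C)CCC[C@@]1(C)O)=C\C=C\C=C(C)\C=C\C=C(/C)C([H])=[C@]=C1C(C)(C)CCC[C@@]1(C)O | intermediate
24 | (5R,6S,5'R,8'R)-5',8'-epoxy-5,6,5',8'-tetrahydro-β,β-carotene-5,6-diol | CC(/C=C/C=C(C)/C=C/[C@]1(O)C(C)(C)CCC[C@@]1(C)O)=C\C=C\C=C(C)\C=C\C=C(/C)[C@H]1C=C2C(C)(C)CCC[C@@]2(C)O1 | target

**Totals and risks**
Total step count: 17. Longest linear sequence: 11 steps (1 → 2 → 3 → 4 → 6 → 7 → 8 → 10 → 12 → 14 → 22 → 24; steps 1, 2, 3, 5, 6, 7, 8, 9, 10, 16, 17).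

The three steps most likely to fail:

(a) The key step, step 17, which bears the label "Proposed new method:". What may go wrong is protonolysis of the polyenyl–rhodium bond by the terminal alkyne C–H or by water, oligomerization of the alkyne on rhodium, leakage into the anti SN2' pathway, or loss of the allene axis on silver before ring closure. The fallback uses known chemistry, sets out from 5 and 22 and comes back at 23. Compound 5 is iodinated at the alkyne terminus (N-iodosuccinimide, AgNO3 cat., acetone) to (1R,6R)-1-(iodoethynyl)-2,2,6-trimethyl-7-oxabicyclo[4.1.0]heptane F1. Suzuki–Miyaura coupling of F1 with 22 (Pd(PPh3)4, aq. K3PO4, THF, rt) forms the same C8'–C9' bond as an sp–sp2 bond and gives the dienyne oxirane (5R,6S,5'R,6'R)-5',6'-epoxy-7',8'-didehydro-5,6,5',6'-tetrahydro-β,β-carotene-5,6-diol F2. Copper hydride SN2' reduction of F2 ((IPr)CuCl with IPr = 1,3-bis(2,6-diisopropylphenyl)imidazol-2-ylidene, NaOtBu, polymethylhydrosiloxane, toluene) delivers hydride to C8' anti to the C6'–O bond, which leaves C9' syn to it and so gives the same allene 23, where the route is rejoined for the AgNO3 stage.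

(b) Step 8. What may go wrong is poor facial selectivity, if the chair with the silyloxy group equatorial or a lithium chelate reacts and puts the alkynyl group cis to the C5 oxygen (trans-diol). The fallback sets out from 4 and comes back at 12, and makes the cis-diol by a retentive opening of the oxirane instead of a carbonyl addition. Wittig reaction of 4 with 1-(triphenylphosphoranylidene)propan-2-one gives (3E)-4-[(1S,6R)-2,2,6-trimethyl-7-oxabicyclo[4.1.0]heptan-1-yl]but-3-en-2-one F3. Pd(PPh3)4-catalysed insertion of CO2 (THF, 1 atm; ionization with inversion, carbonate return with inversion, net retention at C6) gives the cis-fused cyclic carbonate of (3E)-4-[(1S,2R)-1,2-dihydroxy-2,6,6-trimethylcyclohexyl]but-3-en-2-one F4. Horner–Wadsworth–Emmons reaction with triethyl phosphonoacetate (NaH, THF) gives the cyclic carbonate of ethyl (2E,4E)-5-[(1S,2R)-1,2-dihydroxy-2,6,6-trimethylcyclohexyl]-3-methylpenta-2,4-dienoate F5, and i-Bu2AlH reduces both the ester and the carbonate to triol 12.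

(c) Step 10. What may go wrong is ionization or allylic transposition of the tertiary dienyl carbinol and loss of double-bond geometry while the primary hydroxyl is activated as a bromide. The fallback sets out from 12 and comes back at 22, and replaces the Wittig by a Julia–Kocienski olefination. Mitsunobu reaction of 12 with 1-phenyl-1H-tetrazole-5-thiol (PPh3, diisopropyl azodicarboxylate, THF, 0 °C) gives (1S,2R)-2,6,6-trimethyl-1-[(1E,3E)-3-methyl-5-[(1-phenyl-1H-tetrazol-5-yl)sulfanyl]penta-1,3-dien-1-yl]cyclohexane-1,2-diol F6. Oxidation ((NH4)6Mo7O24 cat., H2O2, EtOH, 0 °C) gives the corresponding sulfone F7. Deprotonation of F7 with KN(SiMe3)2 (THF, −78 °C) and addition of aldehyde 21 gives 22.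

**Further compounds**
F1 | step 17 | (1R,6R)-1-(iodoethynyl)-2,2,6-trimethyl-7-oxabicyclo[4.1.0]heptane | IC#C[C@@]12O[C@]1(C)CCCC2(C)C
F2 | step 17 | (5R,6S,5'R,6'R)-5',6'-epoxy-7',8'-didehydro-5,6,5',6'-tetrahydro-β,β-carotene-5,6-diol | CC(/C=C/C=C(C)/C=C/[C@]1(O)C(C)(C)CCC[C@@]1(C)O)=C\C=C\C=C(C)\C=C\C=C(/C)C#C[C@@]12O[C@]1(C)CCCC2(C)C
F3 | step 8 | (3E)-4-[(1S,6R)-2,2,6-trimethyl-7-oxabicyclo[4.1.0]heptan-1-yl]but-3-en-2-one | CC(=O)/C=C/[C@@]12O[C@]1(C)CCCC2(C)C
F4 | step 8 | cis-fused cyclic carbonate of (3E)-4-[(1S,2R)-1,2-dihydroxy-2,6,6-trimethylcyclohexyl]but-3-en-2-one | CC(=O)/C=C/[C@]1(O2)C(C)(C)CCC[C@@]1(C)OC2=O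
F5 | step 8 | cis-fused cyclic carbonate of ethyl (2E,4E)-5-[(1S,2R)-1,2-dihydroxy-2,6,6-trimethylcyclohexyl]-3-methylpenta-2,4-dienoate | CCOC(=O)/C=C(C)/C=C/[C@]1(O2)C(C)(C)CCC[C@@]1(C)OC2=O
F6 | step 10 | (1S,2R)-2,6,6-trimethyl-1-[(1E,3E)-3-methyl-5-[(1-phenyl-1H-tetrazol-5-yl)sulfanyl]penta-1,3-dien-1-yl]cyclohexane-1,2-diol | C(/C=C(C)/C=C/[C@]1(O)C(C)(C)CCC[C@@]1(C)O)Sc1nnnn1-c1ccccc1
F7 | step 10 | (1S,2R)-2,6,6-trimethyl-1-[(1E,3E)-3-methyl-5-[(1-phenyl-1H-tetrazol-5-yl)sulfonyl]penta-1,3-dien-1-yl]cyclohexane-1,2-diol | C(/C=C(C)/C=C/[C@]1(O)C(C)(C)CCC[C@@]1(C)O)S(=O)(=O)c1nnnn1-c1ccccc1
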